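**The leftover.** Teal's last reading leaves 26.4% of the substrate charged in neither column, and its side product has stopped within the scatter, 56.8% then 57.3%, so I treat teal as finished and take its share of target in target plus side product (the selectivity) as the zero of the scale: 22.1%, the finished share. Target ends between 16.1% and 17.6% at the last readings of these four runs, so I read a share above zero as side product still to come.

| flask | substrate | reagent | temperature | remark | time |
|---|---|---|---|---|---|
| red | 0.020 M | 0.014 M | −5 °C | run made earlier |  |
| violet | 0.013 M | 0.014 M | 6 °C | run made earlier |  |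
| blue | 0.030 M | 0.014 M | −5 °C | run made earlier |  |
| teal | 0.020 M | 0.028 M | 6 °C | run made earlier |  |
| eta | 0.020 M (fed, over 3.0 d) | 0.0140 M |  | the addition at −40 °C, then warmed to 0 °C; the feed brings no volume worth counting | 5.0 d |
| epsilon | 0.020 M | 0.0140 M (fed, over 3.0 d) | 0 °C | all else is in the flask from the start; the feed brings no volume worth counting | 5.0 d |
| gamma | 0.020 M | 0.0140 M | 0 °C | everything together at the start | 5.0 d |
| zeta | 0.020 M | 0.0140 M (in portions, 4, over 3.0 d) | 0 °C | first portion at the start, last at 3.0 d | 5.0 d |

| run | time / d | target / % | side product / % |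
|---|---|---|---|
| red | 0.833 | 22.8 | 11.9 |
| red | 1.67 | 19.7 | 23.6 |
| red | 2.50 | 18.3 | 33.1 |
| red | 3.00 | 17.6 | 36.0 |
| violet | 0.250 | 20.6 | 12.0 |
| violet | 0.500 | 17.2 | 22.7 |
| violet | 1.25 | 16.2 | 43.5 |
| violet | 3.00 | 16.1 | 53.2 |
| blue | 0.417 | 22.0 | 5.4 |
| blue | 1.04 | 22.0 | 15.6 |
| blue | 2.08 | 19.1 | 26.7 |
| blue | 3.00 | 16.2 | 30.3 |
| teal | 0.417 | 17.8 | 32.3 |
| teal | 1.04 | 15.4 | 50.1 |
| teal | 2.08 | 17.3 | 56.8 |
| teal | 3.00 | 16.3 | 57.3 |

(standard deviation of a reading: 1 percentage point)

* the best flask by share of target in target plus side product; "all alike" if 1.5 percentage points covers them all (eta / epsilon / gamma / zeta / all alike)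
* share of target in target plus side product at the end, eta
* share of target in target plus side product at the end, epsilon
* share of target in target plus side product at the end, gamma
* share of target in target plus side product at the end, zeta

- the analysis behind the earlier runs scatters by 1 percentage point, standard deviation

**Temperature.** By hand, cold delays side product. Violet, which also differs from red in [substrate], nearly reaches red's side product in 0.500 d against 1.67 d, a factor of 3.34; I take that factor as the effect of temperature, and with 0 °C near the middle of that span, I estimate that 6 °C runs about twice as fast as 0 °C. So gamma's 5.0 d is worth 2.74 d of violet, whose last share is 23.2%. If eta stands still at −40 °C, its 2.00 d after the feed are worth 1.09 d of violet, near violet's share at 1.25 d, 27.1%.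

**Amounts.** By hand, more [reagent] should hurry side product, but teal at 0.028 M and violet at 0.014 M, which also differ in [substrate], end close together in share, so I expect the zero to stay put.

**Dosing.** Held-back reagent delays side product, but epsilon and zeta have their whole charge for the last 2.00 d, so I set them about one point above gamma, with eta best.

**The forecast.** It names eta, with eta 31%, epsilon 30%, gamma 28% and zeta 29%, holding that “selectivity seems set mainly by how far the flask has gone”. My reckoning runs lower for eta and gamma.

**The flasks.** The best is eta: eta 29.8%, epsilon 24.6%, gamma 23.4%, zeta 24.8%. The forecast parts from the flask most at epsilon, 30% against 24.6%.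

    substrate → intermediate B (k = 3.40 × 10⁻⁵ s⁻¹, Ea = 87.0 kJ mol⁻¹)
    target ⇌ isomer of the product (K = 1.80, k = 1.90 × 10⁻⁵ s⁻¹, Ea = 83.0 kJ mol⁻¹, ΔH = −13.0 kJ mol⁻¹)
    substrate → target (k = 2.60 × 10⁻⁵ s⁻¹, Ea = 80.0 kJ mol⁻¹)
    reagent + intermediate B → side product (k = 9.20 × 10⁻⁴ M⁻¹ s⁻¹, Ea = 51.0 kJ mol⁻¹)
    substrate ⇌ intermediate A (K = 0.820, k = 2.60 × 10⁻⁵ s⁻¹, Ea = 88.0 kJ mol⁻¹, ΔH = 24.0 kJ mol⁻¹)
    (constants at 0 °C)

**What to watch.** In eta at 5.00 d, intermediate B halves in 1.4 d by its reaction with reagent, slower than the 0.24 d in which substrate goes to intermediate B, and eta then holds 17.5% of intermediate B. At the finished share, eta's target of 16.1% asks for 18.8% more side product, and eta's share stands at 21.6% by 50.0 d.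

**Second flask.** In a neighbour flask, which is eta with [reagent] at 0.056 M, target of 16.1% at the finished share asks for 56.8% of side product. The computed neighbour flask holds 54.7% of side product, a share of 22.8%.

All runs are calculated with constants of no real substance, and the scatter is random.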